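## The problem

Compound 17 is an unsymmetrical phthalide dimer: a 4,5-dihydrophthalide and an aromatic phthalide joined through a cyclobutane. Unprimed labels denote the dihydrophthalide half (lactone carbonyl C1, ring oxygen O2, enol carbon C3 with butylidene carbon C8, ring B carbons C3a, C4, C5, C6, C7, C7a; ring A is the butenolide C1–O2–C3–C3a–C7a). Primed labels denote the aromatic half (carbonyl C1', oxygen O2', C3', propyl-bearing C8'). The four-membered ring C6–C7–C3'–C8' is fused to ring B along C6–C7 and is spiro to the aromatic lactone at the quaternary carbon C3'. All four cyclobutane carbons are stereogenic (6S,7R,3'R,8'R): C5, C7a, O2' and the propyl group lie on one face, the arene and three hydrogens on the other. There is no stereocentre outside this ring, so the ring fusion can steer C3' and C8' only through the shape of the bicycle, and the absolute sense must come from a catalyst or a separation. The cross-conjugated (Z)-butylidene butenolide of ring A is sensitive to light, acid, base and oxidants and should appear last; the benzylic tertiary C3'–O2' bond must not be ionised, and the cyclobutane must not sit beside a chromophore that can be excited again. The enabling feature is that C6–C7 and C3'–C8' are opposite bonds of the four-membered ring. Removing both leaves C7=C3', the exocyclic alkene of a 3-ylidenephthalide, and C6=C8', a plain 1,2-disubstituted alkene, already joined by C7a, C3a, C4 and C5. If C3a=C7a is held in a furan, which is also a latent ring A, the tether is rigid and cis, and one [2+2] event closes ring B and the cyclobutane together.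

## Retrosynthesis

**Ring A last (17 ⇒ 16 ⇒ 14).** The C3=C8 double bond of 17 is disconnected by formal addition of water to give the γ-hydroxybutenolide 16. Removing the C1 carbonyl oxygen and the C3 hydroxyl together leads to the 2-butylfuran 14 (C1–H, C3–butyl). The neighbouring options are worse: adding a four-carbon unit to a ring A anhydride has to choose between two carbonyls, and carrying the dienyl lactone through a photochemical step exposes a second chromophore. The furan is transparent to a visible-light sensitiser, its oxidation is regiospecific because only C1 bears a hydrogen, and it serves as the cis tether of the key step. Compound 14 is no simpler in skeleton but is free of every sensitive group. The forward steps must oxidise the furan without touching the cyclobutane and form the Z alkene, which is the thermodynamic isomer.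

**Cyclobutane and ring B (14 ⇒ 13).** The bonds C6–C7 and C3'–C8' are cut together. The other pair of cyclobutane bonds (C6–C8' and C7–C3') would give two untethered halves and an intermolecular union with no control of chemo-, regio- or facial selectivity; the single-bond cuts are treated under the roads not taken. The chosen cut gives 13, which is achiral and lacks both ring B and the four-membered ring. The forward reaction must add the excited ylidenephthalide to the Z alkene in the straight sense, with cis fusion, on one enantiotopic face.

**Enol lactone alkene (13 ⇒ 11 + 12).** C7=C3' is cut by carbonyl olefination to the furaldehyde 11 and the phthalidyl phosphonate 12. Closing C3'–O2' onto an alkyne instead would add a step and, with an electron-rich furyl alkyne, risks the six-membered ring. The olefination has only the alkene geometry open, and the triplet state of the key step erases that. Both fragments are small, and 12 is a catalogue compound.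

**Heptenyl chain (11 ⇒ 10 ⇒ 6 + 9; 9 ⇒ 8 ⇒ 7).** The furan–CH2 bond C3a–C4 is cut to the bromofuran acetal 6 and the alkylzinc 9; the coupled acetal 10 is unmasked to 11. Reagent 9 comes from iodide 8 and this from alcohol 7, which brings the Z alkene ready-made. Stepwise homologation of a furylmethanol would cost about five steps and set the Z geometry late. The coupling must work at an electron-rich, doubly flanked C–Br bond without alkene migration.

**Butyl group and furan core (6 ⇒ 5 ⇒ 4 ⇒ 3 ⇒ 2 ⇒ 1).** The C3–butyl bond is cut to the α-furyllithium 5, formed by deprotonation of acetal 4 next to bromine. The bromine serves twice: it acidifies the flanking α-hydrogen and is later the coupling handle. Acetal 4 comes from aldehyde 3, and 3 from symmetrical 1 through the monolithio species 2. A symmetrical furan diester would need ester differentiation and redox steps; here stoichiometry alone differentiates the two bromines.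

## Roads not taken

**Alternative 1:** The cut is C6–C8', read as the outcome of a 1,2-shift, together with C3'–O2'. The precursor is the cyclopropylcarbinol A2. Its C3' is the apex of a cyclopropane fused to ring B at C6–C7 and carries the 2-(methoxycarbonyl)phenyl group and the carbinol carbon C8'; ring B is an enol triflate ester. Ionisation at C8' would make C6 migrate from C3' to C8'. The tertiary benzylic cyclobutyl cation would be captured by the ester carbonyl with loss of its methyl group, giving A1.
- Merits: no photochemistry; the spiro centre and the lactone arise in one event; A2 could come from an enantioselective cyclopropanation with a donor/acceptor carbenoid under a chiral dirhodium tetracarboxylate such as Rh2(DOSP)4 (enantiomer chosen for the configuration of A2). Absolute configuration would rest on a mature catalytic reaction, and in this respect the road is better than the chosen one.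
- Weak points: the C6–C3' and C7–C3' bonds of A2 are nearly equivalent, and migration of C7 gives a constitutional isomer. C8' is correct only if one carbinol epimer, made next to a quaternary carbon, reacts with clean inversion. The lactone oxygen must enter on the concave face, cis to ring B. The cation sits in the cyclopropylcarbinyl–cyclobutyl–homoallyl manifold and is destabilised by the ortho ester. A1 still needs ring A built from the enol triflate, whereas 14 is two steps from 17.
- Comparison: against the better enantiocontrol, the chosen plan sets one step that forms two rings and four stereocentres from an achiral diene, a regiochemistry fixed by ring size, and a resolution fallback for the absolute configuration.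

**Alternative 2:** The cut is again C6–C8', as a ring contraction. A nitrogen atom inserted between C6 and C8' leads to the all-cis octahydroindole A4, a secondary amine with C3' as spiro carbon. An iodonitrene, made from a hypervalent iodine oxidant and an ammonia surrogate in trifluoroethanol, would aminate the nitrogen of A4. The 1,1-diazene loses N2 and the 1,4-biradical C6/C8' collapses to A3.
- Merits: this type of contraction transfers pyrrolidine configuration to the cyclobutane, so the four stereocentres could be assembled in five-membered-ring chemistry where asymmetric cycloadditions are strong. Stereochemical fidelity in the ring-forming step is better defined than in the closure of a triplet biradical, which is an advantage over the chosen plan.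
- Weak points: both radical centres are unstabilised secondary carbons beside a quaternary carbon. β-Scission of C7–C3' to two alkenes, one a conjugated enol lactone, is the expected competing channel. The electrophilic iodine reagent meets the electron-rich β-methoxy enoate of ring B. A4, with four contiguous all-cis centres including the spiro one, is as hard to make as the cyclobutane, so the problem is moved and not solved. Ring A must still follow A3.
- Comparison: the chosen plan sets brevity and convergence against the better stereochemical transfer, and the fact that the required isomer is the least strained outcome of its biradical closure.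

**Alternative 3:** The cut is C7–C3' together with C3'–O2'. Precursor A6 is an aryl ketone (C3'=O, ortho methyl ester) joined through C8' to C6 of a ring B that is a 2-(methoxycarbonyl)cyclohexenone; C7 is the β-carbon of the doubly activated alkene. At a carbon cathode in a divided cell, with SmI2 as mediator (trivalent samarium is reduced back to divalent samarium at the electrode) and an alcohol as proton source, the C3' ketyl would add 4-exo-trig to C7. The alkoxide would then close the spiro-lactone on the ortho ester, giving the enolised β-keto ester A5.
- Merits: the most congested bond is made reductively onto a strongly activated acceptor; the lactone closes by itself; A6 holds only C6 and C8', which ordinary asymmetric conjugate addition and alkylation can set. Absolute configuration is therefore more conventional than in the chosen plan, and the β-keto ester of A5 is a good handle for ring A.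
- Weak points: 4-exo-trig ketyl–alkene closure is the least favourable of its family and needs matched reduction potentials. Here the alkylidene β-keto ester of A6 is reduced more easily than the aryl ketone, which invites acceptor reduction and dimerisation. The configuration at C3' and C7 would depend on samarium chelation in a fully substituted cyclobutane. A6 enolises and isomerises readily. Ring A must still be built from A5.
- Comparison: the chosen plan makes both C–C bonds of the cyclobutane and ring B at once and finishes in two steps; it sets that brevity, and a precursor with no stereocentre to lose, against the conventional stereocontrol of this road.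

Key step: step 7

Assumption: compounds 1, 7 and 12 are taken as catalogue compounds (7 would otherwise follow from hept-3-yn-1-ol by semi-hydrogenation over Pd/CaCO3 poisoned with Pb(OAc)2); locants in the names of 14–17 are the labels defined in the first section.

## Route

Step 1
Reactants: 1 3,4-dibromofuran
Product: 3 4-bromofuran-3-carbaldehyde, via 3-bromo-4-lithiofuran 2 (not isolated)
Conditions: n-BuLi (1.0 equiv), Et2O, −78 °C; DMF, −78 °C to rt; aq NH4Cl
Reagents that add atoms: N,N-dimethylformamide, CN(C)C=O
Why: Bromine–lithium exchange on the symmetrical dibromide stops at the monolithio stage at −78 °C, and formylation of the 3-furyllithium with DMF is standard; the low temperature prevents drift of the lithium to an α-position.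

Step 2
Reactants: 3 4-bromofuran-3-carbaldehyde
Product: 4 2-(4-bromofuran-3-yl)-1,3-dioxolane
Conditions: HOCH2CH2OH, p-TsOH (cat.), PhH, reflux, Dean–Stark
Reagents that add atoms: ethylene glycol, OCCO
Why: Acid-catalysed acetalisation with azeotropic removal of water; the dioxolane hides the electrophilic formyl group from the amide base and the organometallics of steps 3 and 5.

Step 3
Reactants: 4 2-(4-bromofuran-3-yl)-1,3-dioxolane
Product: 6 2-(4-bromo-5-butylfuran-3-yl)-1,3-dioxolane, via 2-(4-bromo-5-lithiofuran-3-yl)-1,3-dioxolane 5 (not isolated)
Conditions: LDA, THF, −78 °C; n-BuI, DMPU, −78 to 0 °C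
Reagents that add atoms: 1-iodobutane, CCCCI
Why: LDA deprotonates bromofurans at the α-position flanking the halogen, whose inductive effect should outweigh the weak coordination of the acetal on the other side; the α-furyllithium, the stable arrangement for a lithio-bromofuran, is then alkylated by the primary iodide (directed metalation, SN2 alkylation).

Step 4
Reactants: 7 (Z)-hept-3-en-1-ol
Product: 8 (Z)-1-iodohept-3-ene
Conditions: I2, PPh3, imidazole, CH2Cl2, 0 °C to rt
Reagents that add atoms: iodine, II
Why: Appel-type iodination of a primary alcohol proceeds by SN2 displacement of the alkoxyphosphonium ion and leaves the Z alkene untouched.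

Step 5
Reactants: 8 (Z)-1-iodohept-3-ene; 6 2-(4-bromo-5-butylfuran-3-yl)-1,3-dioxolane
Product: 11 5-butyl-4-[(Z)-hept-3-en-1-yl]furan-3-carbaldehyde, via (Z)-hept-3-en-1-ylzinc iodide 9 (not isolated), via coupled dioxolane 10 (not isolated)
Conditions: Zn dust (TMSCl, BrCH2CH2Br activation), THF, 40 °C; then 6, Pd(OAc)2 (2 mol %), SPhos (4 mol %), THF, 60 °C; then 1 M HCl, THF, 0 °C to rt
Reagents that add atoms: water, O
Why: Zinc inserts into the primary iodide to give a homoallylic alkylzinc that keeps its alkene geometry; Negishi sp3–sp2 coupling with a biarylphosphine-ligated palladium catalyst tolerates the flanked bromofuran and the acetal. The acidic work-up hydrolyses the dioxolane to the conjugated furaldehyde, which is deactivated towards acid.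

Step 6
Reactants: 11 5-butyl-4-[(Z)-hept-3-en-1-yl]furan-3-carbaldehyde; 12 dimethyl (3-oxo-1,3-dihydro-2-benzofuran-1-yl)phosphonate
Product: 13 (3Z)-3-({5-butyl-4-[(3Z)-hept-3-en-1-yl]furan-3-yl}methylidene)-2-benzofuran-1(3H)-one
Conditions: LiHMDS, THF, −78 °C to rt
Reagents that add atoms: none
Why: Horner–Wadsworth–Emmons olefination of the non-enolisable aldehyde with the stabilised phthalidyl phosphonate anion gives the 3-ylidenephthalide. The Z isomer, in which the furyl group avoids the peri C–H of the phthalide, is the thermodynamically preferred one and is purified by chromatography; any E isomer is not lost, because the triplet state of step 7 interconverts the two.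

Step 7
Reactants: 13 (3Z)-3-({5-butyl-4-[(3Z)-hept-3-en-1-yl]furan-3-yl}methylidene)-2-benzofuran-1(3H)-one
Product: 14 (6S,7R,3'R,8'R)-furan-masked spiro-cyclobutane (3-butyl-4,5,6,7-tetrahydro-2-benzofuran whose C6 and C7 are bridged by C8'H(propyl) and the spiro carbon C3' of a phthalide; C5/C7a/O2'/propyl on one face)
Conditions: fac-Ir(ppy)3 (2 mol %), B-(2,4,6-trifluorophenyl)oxazaborolidine from α,α-diphenylprolinol (the antipode that leads to 14; 50 mol %) activated with AlBr3 (50 mol %), CH2Cl2, −78 °C, 450 nm LEDs, Ar
Reagents that add atoms: none
Why: Proposed new method: energy transfer from excited fac-Ir(ppy)3 to the Lewis-acid-bound furylvinyl enol lactone should give its triplet, a twisted 1,2-biradical at C7 and C3'; C7 adds to C6, and after intersystem crossing C3' couples with C8'. The closest known reaction types are sensitised intramolecular [2+2] photocycloadditions of styrenes and enones with tethered alkenes to bicyclo[4.2.0]octanes, and oxazaborolidine–AlBr3-controlled [2+2] photocycloadditions of coumarins and cinnamates; a 3-ylidenephthalide has not been used as the excited partner. Ring B closes by 6-exo-trig attack of the C7 radical on C6, preferred over 7-endo attack on C8', which fixes the straight regiochemistry; the cyclobutane closes by recombination of the 1,4-biradical C3'/C8'. C6 and C7 come out cis because only the cis-disposed biradical on the furan-fused six-membered ring can reach a four-membered ring, the trans form reverting to 13 by C6–C7 cleavage; their absolute sense is decided by the face of C7 that is attacked, which the aryl group of the oxazaborolidine bound at C1'=O is meant to differentiate. C3' and C8' are set in the closure of a biradical that can rotate, so they are under conformational control: the arene of the planar phthalidyl radical should take the convex face away from ring B and the propyl group should close anti to that arene, which is the arrangement of 14 and the one in which the two Z alkenes start. The step needs chemoselective excitation: complexation should lower the triplet energy so that bound 13 is sensitised in preference to free 13, the furan and the isolated alkene lie out of reach of the sensitiser, and 14 has lost the conjugated chromophore, so cycloreversion is not expected.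

Step 8
Reactants: 14 (6S,7R,3'R,8'R)-furan-masked spiro-cyclobutane
Product: 16 (6S,7R,3'R,8'R)-3-butyl-3-hydroxy butenolide (ring A with C1 lactone carbonyl and C3 bearing OH and butyl; C3 epimers), via furan endoperoxide 15 (not isolated)
Conditions: O2, hν (visible), tetraphenylporphyrin (cat.), CH2Cl2, −78 °C; then i-Pr2NEt, −78 °C to rt
Reagents that add atoms: oxygen, O=O
Why: Singlet oxygen adds to the electron-rich furan in a [4+2] sense; the only bridgehead hydrogen of the endoperoxide is at C1, so base-induced Kornblum–DeLaMare fragmentation places the carbonyl at C1 and the hydroxyl on the butyl-bearing C3. The cyclobutane centres are not touched, and the new hemiketal centre is removed in step 9.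

Step 9
Reactants: 16 (6S,7R,3'R,8'R)-3-butyl-3-hydroxy butenolide
Product: 17 CNP0248594.2 ((6S,7R,3'R,8'R)-(Z)-butylidene lactone)
Conditions: p-TsOH·H2O (cat.), PhMe, 80 °C, 4 Å MS
Reagents that add atoms: none
Why: Acid-catalysed dehydration of the γ-hydroxybutenolide through the acyl-oxocarbenium ion gives the exocyclic enol lactone; the Z isomer, with the propyl group turned away from the C4 methylene, is the thermodynamic product, as in 3-alkylidenephthalide syntheses.

## Compound list

1 | 3,4-dibromofuran | Brc1cocc1Br | starting material
2 | 3-bromo-4-lithiofuran | [Li]c1cocc1Br | intermediate
3 | 4-bromofuran-3-carbaldehyde | O=Cc1cocc1Br | intermediate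
4 | 2-(4-bromofuran-3-yl)-1,3-dioxolane | Brc1cocc1C1OCCO1 | intermediate
5 | 2-(4-bromo-5-lithiofuran-3-yl)-1,3-dioxolane | [Li]c1occ(C2OCCO2)c1Br | intermediate
6 | 2-(4-bromo-5-butylfuran-3-yl)-1,3-dioxolane | CCCCc1occ(C2OCCO2)c1Br | intermediate
7 | (Z)-hept-3-en-1-ol | CCC/C=C\CCO | starting material
8 | (Z)-1-iodohept-3-ene | CCC/C=C\CCI | intermediate
9 | (Z)-hept-3-en-1-ylzinc iodide | CCC/C=C\CC[Zn]I | intermediate
10 | 2-{5-butyl-4-[(Z)-hept-3-en-1-yl]furan-3-yl}-1,3-dioxolane | CCCCc1occ(C2OCCO2)c1CC/C=C\CCC | intermediate
11 | 5-butyl-4-[(Z)-hept-3-en-1-yl]furan-3-carbaldehyde | CCCCc1occ(C=O)c1CC/C=C\CCC | intermediate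
12 | dimethyl (3-oxo-1,3-dihydro-2-benzofuran-1-yl)phosphonate | COP(=O)(OC)C1OC(=O)c2ccccc12 | starting material
13 | (3Z)-3-({5-butyl-4-[(3Z)-hept-3-en-1-yl]furan-3-yl}methylidene)-2-benzofuran-1(3H)-one | CCCCc1occ(/C=C2\OC(=O)c3ccccc23)c1CC/C=C\CCC | intermediate
14 | (6S,7R,3'R,8'R)-furan-masked spiro-cyclobutane: 3-butyl-4,5,6,7-tetrahydro-2-benzofuran fused at C6–C7 to a cyclobutane whose other carbons are C8' (propyl) and C3', the spiro carbon of a 2-benzofuran-1(3H)-one; C5, C7a, O2' and propyl cis | CCCCc1occ2c1CC[C@H]1[C@@H](CCC)[C@@]3(OC(=O)c4ccccc43)[C@@H]21 | intermediate
15 | endoperoxide of 14: O–O bridge from C1 to C3 across the furan, cyclobutane as in 14, bridgehead configuration not defined | CCCCC12OOC(O1)C3=C2CC[C@H]2[C@@H](CCC)[C@@]4(OC(=O)c5ccccc54)[C@@H]32 | intermediate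
16 | (6S,7R,3'R,8'R)-γ-hydroxybutenolide: ring A as 3-butyl-3-hydroxy lactone (C1=O, C3a=C7a), rest as in 14; C3 epimers | CCCCC1(O)OC(=O)C2=C1CC[C@H]1[C@@H](CCC)[C@@]3(OC(=O)c4ccccc43)[C@@H]21 | intermediate
17 | CNP0248594.2, (6S,7R,3'R,8'R)-3-[(Z)-butylidene] lactone | CCC/C=C1\OC(=O)C2=C1CC[C@H]1[C@@H](CCC)[C@@]3(OC(=O)c4ccccc43)[C@@H]21 | target

## Step count and least certain steps

Total steps: 9. Longest linear sequence: 8 steps (1 → 3 → 4 → 6 → 11 → 13 → 14 → 16 → 17; step 4 is a one-step side branch).

**Step 7 (key step, proposed new method).** The most likely failure is poor facial selectivity in the first C–C bond formation. The Lewis acid sits at C1'=O, remote from C7 and across a C7–C3' bond that rotates in the twisted triplet, and uncomplexed 13 can also be sensitised, which gives a racemic background. Loss of diastereocontrol at C8' or C3' during closure of the rotating biradical is the second concern. The fallback sets out from 13 and comes back at 14. Irradiation of 13 with fac-Ir(ppy)3 alone in degassed MeCN, without Lewis acid, is a sensitised intramolecular [2+2] cycloaddition of an aryl-conjugated alkene with a tethered alkene, a known reaction type. It should give the racemate, that is 14 together with its (6R,7S,3'S,8'S) enantiomer F1. Preparative HPLC on a chiral stationary phase separates the two and returns to the route at 14; absolute configuration then comes from resolution, and diastereomers are removed at the same stage.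

**Step 3.** The most likely failure is deprotonation at the wrong α-position (C2, beside the acetal) or incomplete alkylation of 5, because the two α-hydrogens differ only by the inductive effect of bromine against coordination by the dioxolane. The fallback sets out from 1 and comes back at 6, and butylates before the two β-positions are differentiated. α-Lithiation of symmetrical 1 with LDA gives 3,4-dibromo-2-lithiofuran F2 and, with 1-iodobutane, 3,4-dibromo-2-butylfuran F3, where no site question arises. Bromine–lithium exchange with n-BuLi at −78 °C should take place at the less hindered bromine remote from the butyl group to give 3-bromo-2-butyl-4-lithiofuran F4. Formylation with DMF gives 4-bromo-5-butylfuran-3-carbaldehyde F5, and acetalisation as in step 2 gives 6. This trades a deprotonation-site question for an exchange-site question governed by sterics.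

**Step 5.** The most likely failure is slow oxidative addition at the electron-rich, doubly flanked C–Br bond, so that protodezincation of 9 or reduction of 6 competes; alkene migration through β-hydride elimination is a lesser risk. The fallback sets out from 6 and comes back at 10; it reverses the polarity and builds the chain by carbonyl olefination. Bromine–lithium exchange on 6 (t-BuLi, Et2O, −78 °C) gives 2-(5-butyl-4-lithiofuran-3-yl)-1,3-dioxolane F6. Opening of oxetane in the presence of BF3·OEt2 gives 3-[2-butyl-4-(1,3-dioxolan-2-yl)furan-3-yl]propan-1-ol F7, and Dess–Martin oxidation gives 3-[2-butyl-4-(1,3-dioxolan-2-yl)furan-3-yl]propanal F8. A salt-free Wittig reaction with the ylide from butyltriphenylphosphonium bromide and NaHMDS installs the Z alkene and gives 10, which is hydrolysed as in step 5.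

**Step 6.** The most likely failure is poor Z/E selectivity at C7=C3', since elimination from the oxaphosphetane is under kinetic control. This complicates purification of 13, although both isomers should converge in step 7. The fallback sets out from 11 and comes back at 13. Seyferth–Gilbert homologation of 11 with dimethyl (1-diazo-2-oxopropyl)phosphonate and K2CO3 in MeOH gives 2-butyl-4-ethynyl-3-[(Z)-hept-3-en-1-yl]furan F9. Sonogashira coupling with 2-iodobenzoic acid (PdCl2(PPh3)2, CuI, Et3N, DMF) gives 2-({5-butyl-4-[(Z)-hept-3-en-1-yl]furan-3-yl}ethynyl)benzoic acid F10. This cyclises in the same pot, or on treatment with a mild base, by 5-exo-dig anti addition of the carboxylate, which gives the Z enol lactone 13 by mechanism.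

**Step 9.** The most likely failure is incomplete geometric control or acid-induced side reactions at elevated temperature: ionisation at C3'–O2' or migration of the ring A double bonds. The fallback sets out from 16 and comes back at 17. Acetylation of the lactol (Ac2O, DMAP, Et3N, CH2Cl2) gives the γ-acetoxybutenolide F11, and elimination of acetic acid with DBU in warm toluene gives 17 under basic conditions, the classical enol-lactonisation through the pseudo-acid acetate.

## Further compounds

F1 | step 7 | enantiomer of 14, (6R,7S,3'S,8'S)-furan-masked spiro-cyclobutane | CCCCc1occ2c1CC[C@@H]1[C@H](CCC)[C@]3(OC(=O)c4ccccc43)[C@H]21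
F2 | step 3 | 3,4-dibromo-2-lithiofuran | [Li]c1occ(Br)c1Br
F3 | step 3 | 3,4-dibromo-2-butylfuran | CCCCc1occ(Br)c1Br
F4 | step 3 | 3-bromo-2-butyl-4-lithiofuran | CCCCc1occ([Li])c1Br
F5 | step 3 | 4-bromo-5-butylfuran-3-carbaldehyde | CCCCc1occ(C=O)c1Br
F6 | step 5 | 2-(5-butyl-4-lithiofuran-3-yl)-1,3-dioxolane | CCCCc1occ(C2OCCO2)c1[Li]
F7 | step 5 | 3-[2-butyl-4-(1,3-dioxolan-2-yl)furan-3-yl]propan-1-ol | CCCCc1occ(C2OCCO2)c1CCCO
F8 | step 5 | 3-[2-butyl-4-(1,3-dioxolan-2-yl)furan-3-yl]propanal | CCCCc1occ(C2OCCO2)c1CCC=O
F9 | step 6 | 2-butyl-4-ethynyl-3-[(Z)-hept-3-en-1-yl]furan | CCCCc1occ(C#C)c1CC/C=C\CCC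
F10 | step 6 | 2-({5-butyl-4-[(Z)-hept-3-en-1-yl]furan-3-yl}ethynyl)benzoic acid | CCCCc1occ(C#Cc2ccccc2C(=O)O)c1CC/C=C\CCC
F11 | step 9 | (6S,7R,3'R,8'R)-γ-acetoxybutenolide: 16 with the C3 hydroxyl acetylated, C3 epimers | CCCCC1(OC(C)=O)OC(=O)C2=C1CC[C@H]1[C@@H](CCC)[C@@]3(OC(=O)c4ccccc43)[C@@H]21
A1 | alternative 1 | spiro-lactone cyclobutane with ring B as enol triflate methyl ester | COC(=O)C2=C(OS(=O)(=O)C(F)(F)F)CC[C@H]1[C@@H](CCC)[C@@]3(OC(=O)c4ccccc43)[C@@H]21
A2 | alternative 1 | methyl 2-[7-(1-hydroxybutyl)-2-(methoxycarbonyl)-3-(trifluoromethylsulfonyloxy)bicyclo[4.1.0]hept-2-en-7-yl]benzoate, cis-fused, aryl on the ring B face | COC(=O)C1=C(OS(=O)(=O)C(F)(F)F)CC[C@@H]2[C@H]1[C@@]2(c1ccccc1C(=O)OC)[C@H](O)CCC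
A3 | alternative 2 | spiro-lactone cyclobutane with ring B as β-methoxy enoate | COC(=O)C2=C(OC)CC[C@H]1[C@@H](CCC)[C@@]3(OC(=O)c4ccccc43)[C@@H]21
A4 | alternative 2 | methyl 5-methoxy-3'-oxo-2-propyl-1,2,3a,6,7,7a-hexahydrospiro[indole-3,1'-[2]benzofuran]-4-carboxylate, all-cis | COC(=O)C1=C(OC)CC[C@H]2N[C@@H](CCC)[C@@]3(OC(=O)c4ccccc43)[C@@H]12
A5 | alternative 3 | spiro-lactone cyclobutane with ring B as β-keto ester (enol form) | COC(=O)C2=C(O)CC[C@H]1[C@@H](CCC)[C@@]3(OC(=O)c4ccccc43)[C@@H]21
A6 | alternative 3 | methyl 2-{2-[3-(methoxycarbonyl)-4-oxocyclohex-2-en-1-yl]pentanoyl}benzoate | COC(=O)C1=C[C@H]([C@@H](CCC)C(=O)c2ccccc2C(=O)OC)CCC1=O
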